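**Strategy.** Everything rests on disconnecting ring A of the flavone into a four-carbon vinylketene (released from 3-ethoxycyclobutenone) and a two-carbon siloxyalkyne that already carries the 4-methoxybenzyl group. One thermal benzannulation forms C8–C8a, C6–C7 and C4a–C8a. It exploits the fact that ring A is a 2-benzylphloroglucinol: the oxygens on C8a, C7 and C5 around benzylated C8 emerge differentiated, as free hydroxyl (future O1), silyl ether and ethyl ether. The precursor is a triisopropylsilyl ynol ether, ArCH2–C≡C–OSi(i-Pr)3. The single phenol then steers ring C annulation (oxa-Michael addition, acylative closure at C4a), and ether cleavage finishes the route.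

Key step: step 2

Assumption: the terminal alkyne 1-methoxy-4-(prop-2-yn-1-yl)benzene 1 is taken as a purchasable compound; the other starting materials are ordinary catalogue items.

**Step 1**
Reactants: 1 1-methoxy-4-(prop-2-yn-1-yl)benzene
Product: 4 triisopropyl{[3-(4-methoxyphenyl)prop-1-yn-1-yl]oxy}silane, via lithium acetylide 2 (not isolated), via lithium ynolate 3 (not isolated)
Conditions: n-BuLi, THF, −78 °C; LiOOt-Bu (from t-BuOOH + LiN(SiMe3)2, THF, −78 °C), −78 → 0 °C; then i-Pr3SiOTf, −78 → 0 °C; pentane/aq. NaHCO3 work-up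
Reagents that add atoms: tert-butyl hydroperoxide, CC(C)(C)OO; triisopropylsilyl trifluoromethanesulfonate, CC(C)[Si](C(C)C)(C(C)C)OS(=O)(=O)C(F)(F)F
Why: Deprotonation of the terminal C–H at −78 °C is followed by electrophilic oxygen transfer from the lithium peroxide to the acetylide carbon (acetylide oxidation to an ynolate) and O-silylation by the bulky silyl triflate, an established one-pot entry to triisopropylsiloxyalkynes in which the monoanionic acetylide and ynolate protect the benzylic-propargylic CH2 from a second deprotonation.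

**Step 2**
Reactants: 4 triisopropyl{[3-(4-methoxyphenyl)prop-1-yn-1-yl]oxy}silane, 5 3-ethoxycyclobut-2-en-1-one
Product: 10 5-ethoxy-2-(4-methoxybenzyl)-3-[(triisopropylsilyl)oxy]phenol, via vinylketene 6 (not isolated), via vinylcyclobutenone 7 (not isolated), via dienylketene 8 (not isolated), via cyclohexadienone 9 (not isolated)
Conditions: PhMe (0.2 M), 4 (1.3 equiv), slow addition of 5, 80 → 110 °C, sealed tube, Ar
Reagents that add atoms: none
Why: Thermal conrotatory four-electron opening of 5 gives vinylketene 6, whose ketene C=C adds [2+2] to the electron-rich triple bond of 4 (bonds C8–C8a and C6–C7), and the resulting 4-vinylcyclobutenone 7 opens reversibly to dienylketene 8. Ring A is closed by a thermal disrotatory six-electron electrocyclization of 8 that forms C4a–C8a, and dienone 9 aromatises by tautomerisation to the phenol. The closest known reaction type is the Danheiser benzannulation of cyclobutenones with trialkylsiloxyalkynes, which gives resorcinol monosilyl ethers; a 3-alkoxycyclobutenone is a vinylogous ester and therefore a less usual and more reluctant vinylketene source, which is why the temperature is raised in stages. No stereocentre is created in the product (the one in 7 is lost on ring opening). The one selectivity that matters is the orientation of the [2+2] event: the siloxy oxygen pushes electron density onto the benzyl-bearing alkyne carbon, which therefore attacks the electrophilic ketene carbonyl carbon and becomes C8 next to the future phenol carbon C8a. Because the ethoxy-bearing carbon of 6 takes no part in bond formation it ends as C5, so the ketene oxygen emerges as the only free hydroxyl (future O1) between benzylated C8 and unsubstituted C4a.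

**Step 3**
Reactants: 10 5-ethoxy-2-(4-methoxybenzyl)-3-[(triisopropylsilyl)oxy]phenol, 11 ethyl 3-(4-methoxyphenyl)prop-2-ynoate
Product: 12 ethyl (2Z)-3-{5-ethoxy-2-(4-methoxybenzyl)-3-[(triisopropylsilyl)oxy]phenoxy}-3-(4-methoxyphenyl)prop-2-enoate
Conditions: K2CO3 (0.3 equiv), DMF, 4 Å MS, 70 °C
Reagents that add atoms: none
Why: Base-catalysed oxa-Michael addition of the only free phenoxide to the ynoate β-carbon (anti addition, hence drawn as the Z enol ether; the E isomer would serve equally because the geometry equilibrates in the acid of step 5), with O7 masked by the silyl group and water excluded to preserve it.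

**Step 4**
Reactants: 12 ethyl (2Z)-3-{5-ethoxy-2-(4-methoxybenzyl)-3-[(triisopropylsilyl)oxy]phenoxy}-3-(4-methoxyphenyl)prop-2-enoate
Product: 14 (2Z)-3-[5-ethoxy-3-hydroxy-2-(4-methoxybenzyl)phenoxy]-3-(4-methoxyphenyl)prop-2-enoic acid, via phenol ester 13 (not isolated)
Conditions: Bu4NF, THF, 0 °C; then LiOH·H2O, MeOH/H2O, 50 °C; 1 M HCl to pH 3
Reagents that add atoms: lithium hydroxide, [Li+].[OH-]
Why: Fluoride-induced cleavage of the aryl silyl ether is followed by BAc2 saponification of the ethyl ester; the electron-rich push–pull acrylate, further deactivated once phenoxide and carboxylate have formed, should resist hydroxide attack at its β-carbon, and freeing O7 here leaves only alkyl ethers for the last step.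

**Step 5**
Reactants: 14 (2Z)-3-[5-ethoxy-3-hydroxy-2-(4-methoxybenzyl)phenoxy]-3-(4-methoxyphenyl)prop-2-enoic acid
Product: 15 5-ethoxy-7-hydroxy-8-(4-methoxybenzyl)-2-(4-methoxyphenyl)-4H-chromen-4-one
Conditions: P2O5/MeSO3H (Eaton's reagent), 25 °C; poured onto ice
Reagents that add atoms: none
Why: Intramolecular Friedel–Crafts acylation through the mixed anhydride/acylium of a β-aryloxycinnamic acid, the classical flavone ring closure: C4a is the only ring carbon that can reach the acyl carbon through a six-membered transition state and is activated by O1 and the C5 ethoxy group (ortho) and by the C7 hydroxyl (para), while reversible protonation at C3 lets E and Z acids converge.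

**Step 6**
Reactants: 15 5-ethoxy-7-hydroxy-8-(4-methoxybenzyl)-2-(4-methoxyphenyl)-4H-chromen-4-one
Product: 16 5,7-dihydroxy-8-(4-hydroxybenzyl)-2-(4-hydroxyphenyl)-4H-chromen-4-one
Conditions: BBr3 (8 equiv), CH2Cl2, −78 °C → rt; MeOH then H2O quench
Reagents that add atoms: none
Why: Lewis acid mediated ether cleavage (BBr3 dealkylation): bromide attacks the methyl and ethyl carbons of the boron-complexed ethers, the C5 ethoxy group being assisted by chelation to the C4 carbonyl, and the cold aprotic conditions avoid the Wessely–Moser ring opening and reclosure that hot protic acid could trigger in a 5-hydroxy-8-substituted flavone.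

**Compound list**
1 | 1-methoxy-4-(prop-2-yn-1-yl)benzene | COc1ccc(CC#C)cc1 | starting material
2 | lithium acetylide of 1, [3-(4-methoxyphenyl)prop-1-yn-1-yl]lithium | COc1ccc(CC#C[Li])cc1 | intermediate
3 | lithium 3-(4-methoxyphenyl)prop-1-yn-1-olate | COc1ccc(CC#C[O-])cc1.[Li+] | intermediate
4 | triisopropyl{[3-(4-methoxyphenyl)prop-1-yn-1-yl]oxy}silane | COc1ccc(CC#CO[Si](C(C)C)(C(C)C)C(C)C)cc1 | intermediate
5 | 3-ethoxycyclobut-2-en-1-one | CCOC1=CC(=O)C1 | starting material
6 | 3-ethoxybuta-1,3-dien-1-one | CCOC(=C)C=C=O | intermediate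
7 | 4-(1-ethoxyethenyl)-2-(4-methoxybenzyl)-3-[(triisopropylsilyl)oxy]cyclobut-2-en-1-one (racemic) | CCOC(=C)C1C(=O)C(Cc2ccc(OC)cc2)=C1O[Si](C(C)C)(C(C)C)C(C)C | intermediate
8 | (3E)-5-ethoxy-2-(4-methoxybenzyl)-3-[(triisopropylsilyl)oxy]hexa-1,3,5-trien-1-one | O=C=C(Cc1ccc(OC)cc1)/C(O[Si](C(C)C)(C(C)C)C(C)C)=C\C(OCC)=C | intermediate
9 | 5-ethoxy-2-(4-methoxybenzyl)-3-[(triisopropylsilyl)oxy]cyclohexa-2,4-dien-1-one | O=C1CC(OCC)=CC(O[Si](C(C)C)(C(C)C)C(C)C)=C1Cc1ccc(OC)cc1 | intermediate
10 | 5-ethoxy-2-(4-methoxybenzyl)-3-[(triisopropylsilyl)oxy]phenol | CCOc1cc(O)c(Cc2ccc(OC)cc2)c(O[Si](C(C)C)(C(C)C)C(C)C)c1 | intermediate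
11 | ethyl 3-(4-methoxyphenyl)prop-2-ynoate | CCOC(=O)C#Cc1ccc(OC)cc1 | starting material
12 | ethyl (2Z)-3-{5-ethoxy-2-(4-methoxybenzyl)-3-[(triisopropylsilyl)oxy]phenoxy}-3-(4-methoxyphenyl)prop-2-enoate | CCOC(=O)/C=C(\Oc1cc(OCC)cc(O[Si](C(C)C)(C(C)C)C(C)C)c1Cc1ccc(OC)cc1)c1ccc(OC)cc1 | intermediate
13 | ethyl (2Z)-3-[5-ethoxy-3-hydroxy-2-(4-methoxybenzyl)phenoxy]-3-(4-methoxyphenyl)prop-2-enoate | CCOC(=O)/C=C(\Oc1cc(OCC)cc(O)c1Cc1ccc(OC)cc1)c1ccc(OC)cc1 | intermediate
14 | (2Z)-3-[5-ethoxy-3-hydroxy-2-(4-methoxybenzyl)phenoxy]-3-(4-methoxyphenyl)prop-2-enoic acid | OC(=O)/C=C(\Oc1cc(OCC)cc(O)c1Cc1ccc(OC)cc1)c1ccc(OC)cc1 | intermediate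
15 | 5-ethoxy-7-hydroxy-8-(4-methoxybenzyl)-2-(4-methoxyphenyl)-4H-chromen-4-one | CCOc1cc(O)c(Cc2ccc(OC)cc2)c2oc(-c3ccc(OC)cc3)cc(=O)c12 | intermediate
16 | 5,7-dihydroxy-8-(4-hydroxybenzyl)-2-(4-hydroxyphenyl)-4H-chromen-4-one | O=c1cc(-c2ccc(O)cc2)oc2c(Cc3ccc(O)cc3)c(O)cc(O)c12 | target

**Step count and risk**
Total steps: 6. Longest linear sequence: 6 steps (1 to 16).

Steps most likely to fail:

1. Step 2 (benzannulation). The ring opening of the vinylogous-ester cyclobutenone may need temperatures at which the siloxyalkyne isomerises by 1,3-silyl shift to a silylketene. The vinylketene may also be intercepted by the phenol as it forms (O-acylation), consuming both partners. The fallback sets out from 4 and separates ketene generation from heating. Purchased ethyl (2E)-3-ethoxybut-2-enoate is saponified (NaOH, aq. EtOH) to (2E)-3-ethoxybut-2-enoic acid F1 and converted with (COCl)2 and catalytic DMF into (2E)-3-ethoxybut-2-enoyl chloride F2. Slow addition of Et3N to F2 and 4 in CH2Cl2 at 0 °C to rt should effect 1,4-dehydrochlorination to vinylketene 6, which is trapped in situ by [2+2] cycloaddition as cyclobutenone 7. After removal of the ammonium salt, 7 is warmed alone in toluene (80–110 °C) and should pass through 8 and 9 to phenol 10, where the fallback rejoins the route with no ketene left to acylate the product.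

2. Step 3 (oxa-Michael addition). Conjugate addition of a hindered phenoxide to an internal ynoate deactivated by its donor aryl group may be slow, and prolonged heating with base may cause loss of the silyl ether. The fallback sets out from 10 and 11 and replaces conjugate addition by cross-coupling. Anti hydrobromination of 11 (LiBr, AcOH, MeCN, 80 °C) gives ethyl (2Z)-3-bromo-3-(4-methoxyphenyl)prop-2-enoate F3. F3 is joined to 10 by an Ullmann-type C–O vinylation (CuI, N,N-dimethylglycine, Cs2CO3, dioxane, 90 °C), which does not depend on the electrophilicity of the alkyne and retains the alkene geometry. The fallback comes back to the route at 12.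

3. Step 5 (acylative ring closure). In the strong acid, ipso protonation at C8 may lead to loss or migration of the 4-methoxybenzyl group, and intermolecular acylation of the anisole rings or of the free phenol may compete with closure. The fallback sets out from 10 and builds ring C in the reverse bond order without strong acid.
   - Magnesium-mediated ortho-formylation (MgCl2, Et3N, paraformaldehyde, MeCN, reflux) at C4a, the only free ortho carbon, gives 6-ethoxy-2-hydroxy-3-(4-methoxybenzyl)-4-[(triisopropylsilyl)oxy]benzaldehyde F4.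
   - Excess lithium (4-methoxyphenyl)acetylide (1-ethynyl-4-methoxybenzene, n-BuLi, THF, −78 °C) adds to give racemic 3-ethoxy-2-[1-hydroxy-3-(4-methoxyphenyl)prop-2-yn-1-yl]-6-(4-methoxybenzyl)-5-[(triisopropylsilyl)oxy]phenol F5.
   - MnO2 in CH2Cl2 oxidises it to 1-{6-ethoxy-2-hydroxy-3-(4-methoxybenzyl)-4-[(triisopropylsilyl)oxy]phenyl}-3-(4-methoxyphenyl)prop-2-yn-1-one F6.
   - Amine-mediated 6-endo closure (Et2NH, EtOH) should give 5-ethoxy-8-(4-methoxybenzyl)-2-(4-methoxyphenyl)-7-[(triisopropylsilyl)oxy]-4H-chromen-4-one F7.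
   - Bu4NF in THF removes the silyl group, and the fallback comes back to the route at 15.

**Further compounds**
F1 | step 2 | (2E)-3-ethoxybut-2-enoic acid | CCO/C(C)=C/C(=O)O
F2 | step 2 | (2E)-3-ethoxybut-2-enoyl chloride | CCO/C(C)=C/C(=O)Cl
F3 | step 3 | ethyl (2Z)-3-bromo-3-(4-methoxyphenyl)prop-2-enoate | CCOC(=O)/C=C(\Br)c1ccc(OC)cc1
F4 | step 5 | 6-ethoxy-2-hydroxy-3-(4-methoxybenzyl)-4-[(triisopropylsilyl)oxy]benzaldehyde | CCOc1cc(O[Si](C(C)C)(C(C)C)C(C)C)c(Cc2ccc(OC)cc2)c(O)c1C=O
F5 | step 5 | 3-ethoxy-2-[1-hydroxy-3-(4-methoxyphenyl)prop-2-yn-1-yl]-6-(4-methoxybenzyl)-5-[(triisopropylsilyl)oxy]phenol (racemic) | CCOc1cc(O[Si](C(C)C)(C(C)C)C(C)C)c(Cc2ccc(OC)cc2)c(O)c1C(O)C#Cc1ccc(OC)cc1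
F6 | step 5 | 1-{6-ethoxy-2-hydroxy-3-(4-methoxybenzyl)-4-[(triisopropylsilyl)oxy]phenyl}-3-(4-methoxyphenyl)prop-2-yn-1-one | CCOc1cc(O[Si](C(C)C)(C(C)C)C(C)C)c(Cc2ccc(OC)cc2)c(O)c1C(=O)C#Cc1ccc(OC)cc1
F7 | step 5 | 5-ethoxy-8-(4-methoxybenzyl)-2-(4-methoxyphenyl)-7-[(triisopropylsilyl)oxy]-4H-chromen-4-one | CCOc1cc(O[Si](C(C)C)(C(C)C)C(C)C)c(Cc2ccc(OC)cc2)c2oc(-c3ccc(OC)cc3)cc(=O)c12
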